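The earlier runs and the new flask were generated by integration for an exercise; scatter was added.

If a bis adduct couples on at a rate proportional to the partner around it, its fate depends on the partner it has met, so we count turnovers rather than minutes. Substrate takes up coupling partner step by step, through single product and bis adduct to triple product and tetra adduct. Each step releases by-product, which can crystallise, and substrate also pairs to homo dimer.

| flask | substrate | coupling partner | remark | time |
|---|---|---|---|---|
| autumn | 0.40 M | 0.072 M | run made earlier |  |
| dawn | 0.40 M | 1.1 M | run made earlier |  |
| spring | 1 M | 0.36 M | run made earlier |  |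
| south-west | 1.5 M | 0.120 M |  | 1.5 h |
| north-east | 0.60 M | 0.200 M |  | 1.5 h |
| east | 1.5 M | 1.50 M |  | 1.5 h |
| north | 0.40 M | 0.360 M |  | 1.5 h |
| south | 1.5 M | 0.360 M |  | 1.5 h |

| run | time / min | bis adduct / % | triple product / % | tetra adduct / % |
|---|---|---|---|---|
| autumn | 3.00 | 0.4 | 0 | 0 |
| autumn | 8.00 | 0 | 0 | 0 |
| autumn | 15.0 | 0 | 0.1 | 0.4 |
| autumn | 25.0 | 0 | 0.2 | 0.4 |
| autumn | 30.0 | 0.4 | 0.7 | 0.5 |
| autumn | 50.0 | 0.8 | 0 | 0 |
| dawn | 3.00 | 0.4 | 0 | 0 |
| dawn | 8.00 | 2.0 | 0 | 1.0 |
| dawn | 15.0 | 4.6 | 1.1 | 0.2 |
| dawn | 25.0 | 8.8 | 3.5 | 0.3 |
| dawn | 30.0 | 10.7 | 4.5 | 0.4 |
| dawn | 50.0 | 15.2 | 8.5 | 4.4 |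
| spring | 4.00 | 1.2 | 0.7 | 0.3 |
| spring | 12.0 | 0.3 | 0 | 0.2 |
| spring | 20.0 | 0.2 | 0 | 0.5 |
| spring | 30.0 | 1.7 | 0.2 | 0 |
| spring | 50.0 | 2.3 | 0 | 0.3 |

(each reading ± 0.5 percentage points)

- percentages count the substrate that a species holds: one homo dimer counts as two
- by-product is meant together with its crystals
- solid, in amounts per volume of the solution: crystals
- steps under discussion: substrate + coupling partner -> single product + by-product; coupling partner + single product -> bis adduct + by-product; coupling partner + bis adduct -> triple product + by-product; coupling partner + triple product -> tetra adduct + by-product; 2 substrate -> homo dimer; crystals <-> by-product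

- the flasks by share of bis adduct in all that became bis adduct or triple product or tetra adduct, highest first, at 1.5 h (south-west / north-east / east / north / south)
- the same order at 12 h (south-west / north-east / east / north / south)
- the share of bis adduct in all that became bis adduct or triple product or tetra adduct of the flask you put first, at 1.5 h
- the share of bis adduct in all that became bis adduct or triple product or tetra adduct of the flask you put last, at 1.5 h

Let the turnover count be triple product plus tetra adduct over bis adduct; the share asked is then one divided by one plus that count. In the dawn run, partner is charged above substrate, but by 50.0 min the adduct readings account for 0.294 M of it, so the coupling is not pseudo-first-order there, and we use the charged partner as a rough yardstick. Its readings at 50.0 min give a count of 0.849. That yields the turnover dose, the charged partner concentration times time that buys one unit of count: 64.8 M·min, a reading carrying the scatter of 0.5 percentage points.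

Charging east's 1.50 M for 1.5 h against this dose gives a count of 2.08 and a share of 32.4 %. That link is weak, because every coupling spends one partner and east charges as much partner as substrate. So we reforge it, supposing that substrate-derived sites stay near their charge and take partner at this same rate. Partner then decays with a time constant of dose over substrate, 43.2 min in east, shorter than the run. Our count becomes (partner/substrate) × (one minus exp(−substrate × time/dose)), which is 0.875 for east.

At 1.5 h we commit to these shares: south-west 93.5 %, north-east 84.1 %, south 82.6 %, north 72.3 % and east 53.3 %. At 12 h we reckon south-west 92.6 %, south 80.6 %, north-east 75.0 %, north 52.9 % and east 50.0 %.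

The forecast gave south-west > south > north-east > north > east at 1.5 h and south-west > south > north-east > north > east at 12 h, with 95 % and 65 %, holding that “East is last because it has the highest ratio and concentration”; it differs from our reckoning in the second and third places of the earlier order and in the low share.

The flasks give south-west > north-east > south > north > east at 1.5 h and south-west > south > north-east > north > east at 12 h, with 93.3 % first and 49.0 % last.

    substrate + coupling partner → single product + by-product (k = 0.0300 M⁻¹ min⁻¹)
    coupling partner + single product → bis adduct + by-product (k = 0.0250 M⁻¹ min⁻¹)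
    coupling partner + bis adduct → triple product + by-product (k = 0.0430 M⁻¹ min⁻¹)
    coupling partner + triple product → tetra adduct + by-product (k = 0.0350 M⁻¹ min⁻¹)
    2 substrate → homo dimer (k = 0.0160 M⁻¹ min⁻¹)
    crystals ⇌ by-product, rate k6*(cs6 - [by-product]) while solid is left; crystals form when [by-product] > cs6 (solubility = 0.300 M, k = 2.20 min⁻¹)

In east, the first step used substrate at 0.94 of the rate of the path to homo dimer at the start, and 71 % of its turnover up to 1.5 h was done by 0.300 h. At 1.50 h, east held 7.48 % of its partner, with bis adduct at 12.4 %, triple product at 8.21 % and tetra adduct at 4.66 %. Its count stood at 1.04 against our 0.875. With 2.5 M of partner, 1.67 equiv, the same dose reckons a neighbour of east at 1.46 and a share of 40.7 %, and that neighbour stands at 32.2 %.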